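Time is the same in both flasks: ochre and blue are each read after 10 s, and they differ in their charge of X.

    E + X → G + L (k1 = 310 /M/s)
    X + G ⇌ X.G, settled at all times (K2 = 7.1 × 10⁶ /M)
    E + L → E.L (k3 = 1400 /M/s)
    X ⇌ Z (K4 = 0.76, k4 = 0.27 /s)

- ochre: E 0.50 mM; X 0.550 mM; time 10 s
- blue: E 0.50 mM; X 0.830 mM; time 10 s

- part of the E that has reacted at the end, ochre
- part of the E that has reacted at the end, blue
- what raising the concentration of X from its lowest to its highest value here does to the part of the E that has reacted (changes below 5 percentage points count as none) (it rises / no change / it falls)

- a species is counted by the E in it: one E.L counts as two
- run time (ochre): 10 s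

**First instants.** X starts free and begins leaking to Z. In blue, X and Z settle against each other with a half-life of 1.11 s, shorter than the run. So I treat X and Z as one pool in both flasks, and with K4 at 0.76 a share of 56.8% of that pool is free X.

**The middle.** Each making of G and L costs more than it appears to. In ochre, K2 times [X] at the start is 3900, so nearly all G is held by a second X as X.G. In ochre, too, L meets E with a half-life of 0.99 s, shorter than the 4.1 s of E going by reaction with X, so L soon takes a second E into E.L. I therefore count two E and two X for each event. 352 /M/s is then the paired constant, twice k1 times the free share of the pool: both [E] and the pool fall at this constant times [E] times the pool.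

**The end.** In this reckoning the gap between pool and E stays fixed, at 0.0500 mM in ochre and 0.330 mM in blue, which makes E the limiting reagent. This is second order with both partners running down. The part of E left is the gap over the charge of X times exp(constant × gap × time), less the charge of E. I get 67.9% reacted for ochre and 84.7% for blue.

**The forecast.** It gives 69% for ochre and 84% for blue, so for more X, it rises, on the ground that “the extra X in blue keeps the reaction running”. Its ochre figure is higher than mine, its blue figure lower.

**The result.** Ochre reaches 66.5% and blue 83.5%: with more X, it rises, by 17 percentage points. At 10.0 s, ochre holds 60.8% of its charged E as E.L against 5.70% as L. Put to blue read at 2.5 s, the paired constant 352 /M/s gives 45.9% reacted, and that reading stands at 44.9%.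

All constants are those of an exercise, and the outcome is calculated.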